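I must pick the next charge. The candidates are ash, oak and maple, all at the same equivalents and phase ratio as the two earlier runs.

| setting | south | west | ash | oak | maple |
|---|---|---|---|---|---|
| starting material | 0.021 M | 0.066 M | 0.025 M | 0.050 M | 0.10 M |
| reagent in the second phase | 0.80 equiv | 0.80 equiv | 0.800 equiv | 0.800 equiv | 0.800 equiv |
| remark | run made earlier | run made earlier |  |  |  |
| time |  |  | 20 min | 20 min | 20 min |
| volume of the second phase over the first |  |  | 0.25 | 0.25 | 0.25 |

| run | time / min | product / % | starting material / % |
|---|---|---|---|
| south | 3.00 | 2.5 | 95.9 |
| south | 6.00 | 3.6 | 93.2 |
| south | 10.0 | 6.2 | 88.5 |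
| south | 12.0 | 6.1 | 86.7 |
| south | 15.0 | 8.5 | 84.7 |
| south | 20.0 | 9.4 | 80.7 |
| west | 3.00 | 6.0 | 89.2 |
| west | 6.00 | 10.3 | 80.4 |
| west | 10.0 | 16.1 | 71.7 |
| west | 12.0 | 17.6 | 66.9 |
| west | 15.0 | 19.6 | 62.3 |
| west | 20.0 | 24.1 | 55.7 |

(scatter of a reading: 0.5 percentage points)

- in the second phase: reagent in the second phase; everything else is in the first
- charges count per volume of the first phase; a concentration in a rate is the amount of a species over the volume of its own phase; every rate counts per litre of the first phase
- the earlier runs hold the two phases in the same ratio of volumes as the flask asked about
- "hardly changes" means that all values lie within two and a half points (for a concentration: within two and a half percent of the largest)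

- [product] at the end for ash, oak, maple, in this order
- how the row runs (falls all the way / falls, then rises / rises, then falls / rises all the way / hardly changes)

In each earlier run, the reciprocal of the fraction of starting material left climbs about linearly with time, and it climbs faster at the higher charge. The west run, with 55.7% left after 20.0 min, gives 0.603 M⁻¹ min⁻¹ for that reciprocal minus one, divided by charge and time; I call this the loss constant and freeze it. The south run gives 0.569 M⁻¹ min⁻¹, but I trust the west run more, because it has lost 44.3% against 19.3%, so the same scatter weighs less.

Product per starting material lost, the selectivity, reads 0.544 in the west run and 0.487 in the south run, so the more dilute south run shows no better selectivity.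

The fraction left is one over one plus loss constant times charge times time. With the west selectivity, I reckon 0.00315 M for ash, 0.0102 M for oak and 0.0297 M for maple. By this reckoning maple gives the most product per litre, and also more per charge than ash, 29.7% against 12.6%. So I charge maple, although 0.10 M lies above the west charge of 0.066 M.

The forecast gives 0.0031 M, 0.01 M and 0.0292 M, a row that rises all the way, holding that “selectivity doesn't depend on concentration”.

The flasks give 0.00298 M, 0.00991 M and 0.0297 M, a row that rises all the way.

    starting material + reagent in the reaction phase ⇌ product (K = 150 M⁻¹, k = 1.40 M⁻¹ min⁻¹)
    2 starting material → homo dimer (k = 0.140 M⁻¹ min⁻¹)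
    reagent in the reaction phase ⇌ reagent in the second phase, rate k3*([reagent in the reaction phase] - [reagent in the second phase]/K3) per volume of the first phase (partition coefficient = 9.50, kL = 2.70 min⁻¹)

The loss constant reckons 45.4% left for maple, where 44.9% stood, and 76.8% for oak after 10.0 min, where 77.0% stood. It counts two paths together: maple's lost starting material stands as product, 29.7%, and homo dimer, 25.4%. The forecast's value for maple stops holding in a run where the reagent in the second phase does not shrink; in maple after 20.0 min it is down to 44.4% of its own charge. Held at its charge, that supply lifts product in maple from 0.0297 M to 0.0463 M.

The numbers in the tables stem from a simulated flask for an exercise; noise was put on by code.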